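(Readings and results come from a simulation with made-up constants.)

A millimolar is the unit in which we book partner, since the scheme spends it one for one on protic impurity and on each turn of the catalyst, so the concentration to watch is the working partner: c(partner) as charged, less c(protic impurity) as charged, less the starting material converted, which for the flask at 50% conversion is 12.0 mM.

| setting | north-west | south-west | east | flask |
|---|---|---|---|---|
| starting material | 20 mM | 20 mM | 20 mM | 20 mM |
| partner | 36 mM | 57 mM | 26 mM | 26.0 mM |
| protic impurity | 4 mM | 4 mM | 6 mM | 4.00 mM |
| free catalyst | 46 µM | 46 µM | 46 µM | 46 µM |
| stray impurity | 13 µM | 13 µM | 13 µM | 13 µM |
| remark | run made earlier | run made earlier | run made earlier |  |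

- north-west (time / h: product / %, starting material / %): 0.200: 5.5, 94.9; 0.333: 6.5, 94.2; 0.667: 14.2, 87.7; 1.33: 26.1, 73.4; 2.50: 46.0, 55.3
- south-west (time / h: product / %, starting material / %): 0.200: 1.6, 96.0; 0.667: 14.4, 85.2; 1.00: 22.7, 79.1; 1.50: 31.6, 69.8; 2.50: 50.9, 49.9
- east (time / h: product / %, starting material / %): 0.200: 5.9, 97.4; 0.333: 7.3, 94.0; 0.667: 13.5, 88.1; 1.33: 20.9, 78.4; 2.50: 38.3, 61.1

(scatter of a reading: 1 percentage point)

- what was read earlier has a scatter of 1 percentage point, one standard deviation
- what may be going on: partner + free catalyst <-> catalyst intermediate A; catalyst intermediate A -> catalyst intermediate B; starting material + catalyst intermediate B <-> catalyst intermediate C; catalyst intermediate C -> free catalyst + product; free catalyst + stray impurity -> spent catalyst; partner + protic impurity -> quenched reagent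
- no earlier run changes the charge of free catalyst; that part of a forecast is a guess

* factor on the rate of making product when 50% of the starting material are converted if partner is charged twice over
* factor on the rate when 50% of the starting material are converted if free catalyst is charged at 250 µM instead

Run the flask slowly. In the first instants we book two side reactions: stray impurity takes catalyst one for one, leaving 33.0 µM of the 46 µM charged, and protic impurity begins on partner, of which we expect it to take 4.00 mM in the course of the run. In the middle the readings of the earlier runs climb close to a straight line, so we treat the rate as a function of working partner that saturates. Averaged from the start to 2.50 h, the south-west run makes product at 4.07 mM/h with a mean working partner of 47.9 mM, counting half the final product as spent, and the east run makes it at 3.06 mM/h with 16.2 mM. Through these two readings, the saturation partner, where the rate reaches half its ceiling, reads 9.65 mM. The flask at 50% conversion stands above it, so we reckon an order in working partner of 0.446. Towards the end, starting material is the limiting reagent, working partner heads for 2.00 mM, and our order climbs to 0.828.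

Charging partner twice over gives 38.0 mM of working partner at the same conversion, so we commit to a factor of 1.44. For catalyst we can only guess, taking the rate as following what the stray impurity leaves, which gives 7.18. The forecast, built on its “effective average partner”, gave 1.45 and 7.2. The simulation gives 1.42 and 7.26, with the flask reaching 50% conversion at 3.27 h and making product there at 2.53 mM/h.

    partner + free catalyst ⇌ catalyst intermediate A (K = 160 /M, k = 6.50 /M/s)
    catalyst intermediate A → catalyst intermediate B (k = 0.0710 /s)
    starting material + catalyst intermediate B ⇌ catalyst intermediate C (K = 4500 /M, k = 12.0 /M/s)
    catalyst intermediate C → free catalyst + product (k = 0.230 /s)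
    free catalyst + stray impurity → spent catalyst (k = 3100 /M/s)
    partner + protic impurity → quenched reagent (k = 0.0810 /M/s)

In the flask protic impurity is down to 0.0173% of its charge at 1.50 h, with 4.00 mM of quenched reagent standing, so the working partner of 12.0 mM has that loss taken off. The run with the step from partner and protic impurity to quenched reagent taken away keeps 16.0 mM of working partner, for which our curve gives a factor of 1.13. That step is one part of the reason for the rate in the flask: the rate at 50% conversion without it, as a multiple of the actual one, stands at 1.12. Among the runs with a step taken away, the largest single effect on that rate in the flask comes from the step from free catalyst and stray impurity to spent catalyst, without which the multiple stands at 1.39.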